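The α-methylene-γ-butyrolactone (ring O–C12–C11–C7–C6; germacrane numbering) is read as 2-bromoacrylic acid added across a C6=C7 double bond. A palladium-catalysed diene heteroannulation forms C11–C7 and O–C6 in one operation on an acyclic (E)-dienyl silyl ether, whose second alkene (C5=CMe2) carries the π-allyl intermediate and is later cleaved to the C5 aldehyde. The C8 stereocentre, set by CBS reduction, directs the face at C7, and C6 follows as the trans-lactone. The ten-membered ring is closed last by a Nozaki–Hiyama–Kishi reaction of a C4 alkenyl iodide (unmasked from a vinylsilane) with the C5 aldehyde, which creates the C5 carbinol and the exocyclic C4 methylene together.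

Key step: step 7

Remark: germacrane numbering of the target is used in the explanations (ring C1–C10; lactone carbons C11, C12, C13; ester carbon C14; exocyclic methylene C15). Compounds 5–7 are mixtures at the phosphorus-bearing carbon, which converge in step 6.

Step 1
Reactants: 1 3-methylbut-2-enal; 2 1-chloro-3-(triphenylphosphoranylidene)propan-2-one
Product: 3 (3E)-1-chloro-6-methylhepta-3,5-dien-2-one
Conditions: PhMe, 80 °C
Reagents that add atoms: none
Why: Wittig olefination with a ketone-stabilised ylide, which reacts only at the aldehyde and should give the E enone while leaving the chloromethyl group for the next step.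

Step 2
Reactants: 3 (3E)-1-chloro-6-methylhepta-3,5-dien-2-one; 4 methyl 2-(diethoxyphosphoryl)acetate
Product: 5 methyl (5E)-2-(diethoxyphosphoryl)-8-methyl-4-oxonona-5,7-dienoate (racemic at C2)
Conditions: 4 (2 equiv), NaH, THF, 0 °C; then 3, NaI (cat.), 0 °C → rt
Reagents that add atoms: none
Why: SN2 alkylation of the sodium phosphonoacetate by the highly reactive α-chloro ketone (iodide catalysis) should outrun conjugate addition to the dienone, and the excess of 4 limits double alkylation.

Step 3
Reactants: 5 methyl (5E)-2-(diethoxyphosphoryl)-8-methyl-4-oxonona-5,7-dienoate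
Product: 6 methyl (4R,5E)-2-(diethoxyphosphoryl)-4-hydroxy-8-methylnona-5,7-dienoate (both C2 epimers)
Conditions: (S)-2-methyl-CBS-oxazaborolidine (20 mol %), catecholborane, PhMe, −78 °C; MeOH, pH 7 buffer
Reagents that add atoms: none
Why: Corey–Bakshi–Shibata 1,2-reduction in which the dienyl group acts as the large and the CH2 group as the small substituent, so the (S)-catalyst should give the (4R)-carbinol (C8 of the target); the labile γ-hydroxy ester is carried on at once.

Step 4
Reactants: 6 methyl (4R,5E)-2-(diethoxyphosphoryl)-4-hydroxy-8-methylnona-5,7-dienoate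
Product: 7 methyl (4R,5E)-4-[(tert-butyldimethylsilyl)oxy]-2-(diethoxyphosphoryl)-8-methylnona-5,7-dienoate
Conditions: TBSOTf, 2,6-lutidine, CH2Cl2, −78 °C
Reagents that add atoms: tert-butyldimethylsilyl trifluoromethanesulfonate, CC(C)(C)[Si](C)(C)OS(=O)(=O)C(F)(F)F
Why: Silylation of the dienylic alcohol gives an ether that cannot lactonise onto the C14 ester and is not ionised by palladium later; the stereocentre is untouched.

Step 5
Reactants: 8 (1-bromoethenyl)trimethylsilane; 9 prop-2-enal (acrolein)
Product: 12 4-(trimethylsilyl)pent-4-enal, via Grignard reagent 10 (not isolated), via silyl enol ether 11 (not isolated)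
Conditions: Mg, THF, rt; then CuBr·SMe2 (5 mol %), Me3SiCl, 9, −78 °C; dilute aq. HCl
Reagents that add atoms: none
Why: Grignard formation, then copper-catalysed, Me3SiCl-accelerated conjugate addition of the 1-silylvinyl group to acrolein; hydrolysis of the silyl enol ether releases the aldehyde that carries the masked alkenyl iodide.

Step 6
Reactants: 7 methyl (4R,5E)-4-[(tert-butyldimethylsilyl)oxy]-2-(diethoxyphosphoryl)-8-methylnona-5,7-dienoate; 12 4-(trimethylsilyl)pent-4-enal
Product: 13 methyl (2E,4R,5E)-4-[(tert-butyldimethylsilyl)oxy]-8-methyl-2-[4-(trimethylsilyl)pent-4-en-1-ylidene]nona-5,7-dienoate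
Conditions: NaH, THF, 0 °C; then 12, 0 °C → rt
Reagents that add atoms: none
Why: Horner–Wadsworth–Emmons olefination of the α-substituted phosphonoacetate with an aliphatic aldehyde should give mainly the E trisubstituted enoate (ester trans to the new chain, the C10=C1 geometry of the target); a minor Z isomer would be removed by chromatography.

Step 7
Reactants: 13 methyl (2E,4R,5E)-4-[(tert-butyldimethylsilyl)oxy]-8-methyl-2-[4-(trimethylsilyl)pent-4-en-1-ylidene]nona-5,7-dienoate; 14 2-bromoprop-2-enoic acid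
Product: 15 methyl (2E,4R)-4-[(tert-butyldimethylsilyl)oxy]-4-[(2R,3S)-4-methylidene-2-(2-methylprop-1-en-1-yl)-5-oxooxolan-3-yl]-2-[4-(trimethylsilyl)pent-4-en-1-ylidene]butanoate
Conditions: 14 (2.5 equiv), Pd(OAc)2 (10 mol %), n-Bu4NCl, Na2CO3, DMF, 60 °C
Reagents that add atoms: none
Why: Zerovalent palladium (formed from Pd(OAc)2) inserts into the C–Br bond of the 2-bromoacrylate, the alkenylpalladium adds syn across C6=C7 at the less substituted diene terminus C7 (C11–C7 bond), and the resulting π-allylpalladium spanning C6–C5–CMe2 is captured at C6 by the tethered carboxylate (O–C6 bond) with release of zerovalent palladium. The closest known reaction type is the Larock heteroannulation of 1,3-dienes by aryl or vinylic halides that carry a carboxylic acid. The lactone ring closes by attack of the carboxylate oxygen on the proximal allyl terminus (five-membered ring, exo mode); the seven-membered alternative at the dimethyl-substituted terminus is disfavoured. C7 is controlled by the C8 stereocentre: in the conformer with C8–H eclipsing the alkene (minimised A(1,3) strain), palladium and the migrating alkenyl group should approach the face anti to the bulky silyloxy group. C6 is controlled by C7: net syn addition to the E alkene and reversible ionisation of the allylic lactone both lead to the trans-β,γ-disubstituted lactone. The step needs regioselectivity for C7 over the CMe2 terminus and chemoselectivity for the diene over the trisubstituted enoate and the 2-silylalkene; both are secured by substitution, since a fully substituted terminus and hindered, non-conjugated alkenes insert far more slowly.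

Step 8
Reactants: 15 methyl (2E,4R)-4-[(tert-butyldimethylsilyl)oxy]-4-[(2R,3S)-4-methylidene-2-(2-methylprop-1-en-1-yl)-5-oxooxolan-3-yl]-2-[4-(trimethylsilyl)pent-4-en-1-ylidene]butanoate
Product: 16 methyl (2E,4R)-4-hydroxy-4-[(2R,3R)-4-methylidene-2-(2-methylprop-1-en-1-yl)-5-oxooxolan-3-yl]-2-[4-(trimethylsilyl)pent-4-en-1-ylidene]butanoate
Conditions: HF·pyridine, pyridine, THF, 0 °C → rt
Reagents that add atoms: none
Why: Buffered fluoride cleavage of the Si–O bond spares the lactone, the esters and the carbon-bound trimethylsilyl group; the γ-hydroxy ester is used crude so that it does not lactonise onto C14.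

Step 9
Reactants: 16 methyl (2E,4R)-4-hydroxy-4-[(2R,3R)-4-methylidene-2-(2-methylprop-1-en-1-yl)-5-oxooxolan-3-yl]-2-[4-(trimethylsilyl)pent-4-en-1-ylidene]butanoate; 17 (2Z)-2-methylbut-2-enoic acid (angelic acid)
Product: 19 methyl (2E,4R)-4-{[(2Z)-2-methylbut-2-enoyl]oxy}-4-[(2R,3R)-4-methylidene-2-(2-methylprop-1-en-1-yl)-5-oxooxolan-3-yl]-2-[4-(trimethylsilyl)pent-4-en-1-ylidene]butanoate, via mixed anhydride 18 (not isolated)
Conditions: 17, 2,4,6-trichlorobenzoyl chloride, Et3N, PhMe, rt; then 16, 70 °C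
Reagents that add atoms: none
Why: Yamaguchi esterification through the mixed anhydride without DMAP acylates the secondary alcohol while avoiding Z to E isomerisation of the angelate; C8 keeps its configuration because only the acyl–oxygen bond is formed.

Step 10
Reactants: 19 methyl (2E,4R)-4-{[(2Z)-2-methylbut-2-enoyl]oxy}-4-[(2R,3R)-4-methylidene-2-(2-methylprop-1-en-1-yl)-5-oxooxolan-3-yl]-2-[4-(trimethylsilyl)pent-4-en-1-ylidene]butanoate
Product: 20 methyl (2E,4R)-2-(4-iodopent-4-en-1-ylidene)-4-{[(2Z)-2-methylbut-2-enoyl]oxy}-4-[(2R,3R)-4-methylidene-2-(2-methylprop-1-en-1-yl)-5-oxooxolan-3-yl]butanoate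
Conditions: NIS, 2,6-lutidine, (CF3)2CHOH, 0 °C
Reagents that add atoms: N-iodosuccinimide, O=C1CCC(=O)N1I
Why: Ipso-iododesilylation of the 2-silylalkene in the ionising, non-nucleophilic fluoroalcohol should be much faster than attack on the isobutenyl group, which is deactivated by the allylic acyloxy group; the alkenyl iodide thus appears only after all palladium chemistry.

Step 11
Reactants: 20 methyl (2E,4R)-2-(4-iodopent-4-en-1-ylidene)-4-{[(2Z)-2-methylbut-2-enoyl]oxy}-4-[(2R,3R)-4-methylidene-2-(2-methylprop-1-en-1-yl)-5-oxooxolan-3-yl]butanoate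
Product: 22 methyl (2E,4R)-4-[(2S,3R)-2-formyl-4-methylidene-5-oxooxolan-3-yl]-2-(4-iodopent-4-en-1-ylidene)-4-{[(2Z)-2-methylbut-2-enoyl]oxy}butanoate, via diol 21 (not isolated)
Conditions: OsO4 (5 mol %), NMO, acetone/H2O, 0 °C → rt; then NaIO4, pH 7 buffer
Reagents that add atoms: osmium tetroxide, O=[Os](=O)(=O)=O; N-methylmorpholine N-oxide, C[N+]1([O-])CCOCC1
Why: Lemieux–Johnson-type cleavage (dihydroxylation, then periodate glycol cleavage): OsO4 should select the only electron-rich, trisubstituted alkene over the conjugated alkenes and the iodoalkene, revealing the C5 aldehyde without touching C6.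

Step 12
Reactants: 22 methyl (2E,4R)-4-[(2S,3R)-2-formyl-4-methylidene-5-oxooxolan-3-yl]-2-(4-iodopent-4-en-1-ylidene)-4-{[(2Z)-2-methylbut-2-enoyl]oxy}butanoate
Product: 23 methyl (3aR,4R,6E,11S,11aS)-11-hydroxy-3,10-dimethylidene-4-{[(2Z)-2-methylbut-2-enoyl]oxy}-2-oxo-2,3,3a,4,5,8,9,10,11,11a-decahydrocyclodeca[b]furan-6-carboxylate (target)
Conditions: CrCl2 (8 equiv), NiCl2 (2 mol %), DMSO/THF, 0.002 M, rt, slow addition of 22
Reagents that add atoms: none
Why: Nozaki–Hiyama–Kishi reaction: the alkenylchromium formed from the iodide under nickel catalysis adds to the aldehyde at high dilution to close the ten-membered ring; with the C6–O bond anti to the incoming nucleophile and the aldehyde oxygen on the periphery of the forming ring, the 5S carbinol should result.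

Compound list
1 | 3-methylbut-2-enal | CC(C)=CC=O | starting material
2 | 1-chloro-3-(triphenylphosphoranylidene)propan-2-one | ClCC(=O)C=P(c1ccccc1)(c1ccccc1)c1ccccc1 | starting material
3 | (3E)-1-chloro-6-methylhepta-3,5-dien-2-one | CC(C)=C/C=C/C(=O)CCl | intermediate
4 | methyl 2-(diethoxyphosphoryl)acetate | CCOP(=O)(OCC)CC(=O)OC | starting material
5 | methyl (5E)-2-(diethoxyphosphoryl)-8-methyl-4-oxonona-5,7-dienoate | CC(C)=C/C=C/C(=O)CC(C(=O)OC)P(=O)(OCC)OCC | intermediate
6 | methyl (4R,5E)-2-(diethoxyphosphoryl)-4-hydroxy-8-methylnona-5,7-dienoate | CC(C)=C/C=C/[C@H](O)CC(C(=O)OC)P(=O)(OCC)OCC | intermediate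
7 | methyl (4R,5E)-4-[(tert-butyldimethylsilyl)oxy]-2-(diethoxyphosphoryl)-8-methylnona-5,7-dienoate | CC(C)=C/C=C/[C@H](O[Si](C)(C)C(C)(C)C)CC(C(=O)OC)P(=O)(OCC)OCC | intermediate
8 | (1-bromoethenyl)trimethylsilane | C=C(Br)[Si](C)(C)C | starting material
9 | prop-2-enal | C=CC=O | starting material
10 | bromo[1-(trimethylsilyl)ethenyl]magnesium | C=C([Mg]Br)[Si](C)(C)C | intermediate
11 | trimethyl{[4-(trimethylsilyl)penta-1,4-dien-1-yl]oxy}silane | C=C(CC=CO[Si](C)(C)C)[Si](C)(C)C | intermediate
12 | 4-(trimethylsilyl)pent-4-enal | C=C(CCC=O)[Si](C)(C)C | intermediate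
13 | methyl (2E,4R,5E)-4-[(tert-butyldimethylsilyl)oxy]-8-methyl-2-[4-(trimethylsilyl)pent-4-en-1-ylidene]nona-5,7-dienoate | CC(C)=C/C=C/[C@H](O[Si](C)(C)C(C)(C)C)C/C(C(=O)OC)=C\CCC(=C)[Si](C)(C)C | intermediate
14 | 2-bromoprop-2-enoic acid | C=C(Br)C(=O)O | starting material
15 | methyl (2E,4R)-4-[(tert-butyldimethylsilyl)oxy]-4-[(2R,3S)-4-methylidene-2-(2-methylprop-1-en-1-yl)-5-oxooxolan-3-yl]-2-[4-(trimethylsilyl)pent-4-en-1-ylidene]butanoate | C=C1C(=O)O[C@H](C=C(C)C)[C@H]1[C@H](O[Si](C)(C)C(C)(C)C)C/C(C(=O)OC)=C\CCC(=C)[Si](C)(C)C | intermediate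
16 | methyl (2E,4R)-4-hydroxy-4-[(2R,3R)-4-methylidene-2-(2-methylprop-1-en-1-yl)-5-oxooxolan-3-yl]-2-[4-(trimethylsilyl)pent-4-en-1-ylidene]butanoate | C=C1C(=O)O[C@H](C=C(C)C)[C@H]1[C@H](O)C/C(C(=O)OC)=C\CCC(=C)[Si](C)(C)C | intermediate
17 | (2Z)-2-methylbut-2-enoic acid (angelic acid) | C/C=C(/C)C(=O)O | starting material
18 | (2Z)-2-methylbut-2-enoic 2,4,6-trichlorobenzoic anhydride | C/C=C(/C)C(=O)OC(=O)c1c(Cl)cc(Cl)cc1Cl | intermediate
19 | methyl (2E,4R)-4-{[(2Z)-2-methylbut-2-enoyl]oxy}-4-[(2R,3R)-4-methylidene-2-(2-methylprop-1-en-1-yl)-5-oxooxolan-3-yl]-2-[4-(trimethylsilyl)pent-4-en-1-ylidene]butanoate | C=C1C(=O)O[C@H](C=C(C)C)[C@H]1[C@H](OC(=O)/C(C)=C\C)C/C(C(=O)OC)=C\CCC(=C)[Si](C)(C)C | intermediate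
20 | methyl (2E,4R)-2-(4-iodopent-4-en-1-ylidene)-4-{[(2Z)-2-methylbut-2-enoyl]oxy}-4-[(2R,3R)-4-methylidene-2-(2-methylprop-1-en-1-yl)-5-oxooxolan-3-yl]butanoate | C=C1C(=O)O[C@H](C=C(C)C)[C@H]1[C@H](OC(=O)/C(C)=C\C)C/C(C(=O)OC)=C\CCC(=C)I | intermediate
21 | methyl (2E,4R)-4-[(2S,3R)-2-(1,2-dihydroxy-2-methylpropyl)-4-methylidene-5-oxooxolan-3-yl]-2-(4-iodopent-4-en-1-ylidene)-4-{[(2Z)-2-methylbut-2-enoyl]oxy}butanoate (carbinol epimers) | C=C1C(=O)O[C@H](C(O)C(C)(C)O)[C@H]1[C@H](OC(=O)/C(C)=C\C)C/C(C(=O)OC)=C\CCC(=C)I | intermediate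
22 | methyl (2E,4R)-4-[(2S,3R)-2-formyl-4-methylidene-5-oxooxolan-3-yl]-2-(4-iodopent-4-en-1-ylidene)-4-{[(2Z)-2-methylbut-2-enoyl]oxy}butanoate | C=C1C(=O)O[C@H](C=O)[C@H]1[C@H](OC(=O)/C(C)=C\C)C/C(C(=O)OC)=C\CCC(=C)I | intermediate
23 | methyl (3aR,4R,6E,11S,11aS)-11-hydroxy-3,10-dimethylidene-4-{[(2Z)-2-methylbut-2-enoyl]oxy}-2-oxo-2,3,3a,4,5,8,9,10,11,11a-decahydrocyclodeca[b]furan-6-carboxylate | C=C1C(=O)O[C@H]2[C@H]1[C@H](OC(=O)/C(C)=C\C)C/C(C(=O)OC)=C\CCC(=C)[C@@H]2O | target

Total step count: 12. Longest linear sequence: 11 steps (steps 1–4 and 6–12; step 5 is the side branch).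

Steps most likely to fail

Step 7. What may go wrong: slow carbopalladation of the hindered internal diene terminus, loss of the π-allyl intermediate by β-hydride elimination, or insufficient facial selectivity at C7. The fallback is a radical–polar lactone annulation that sets out from 13 and returns at 15. Oxidation of (diethoxyphosphoryl)acetic acid with Mn(OAc)3·2H2O and Cu(OAc)2 in AcOH at 60 °C should add the carboxymethyl radical to C7; oxidation of the allyl radical and capture by the carboxylate at C6 would give the α-(diethoxyphosphoryl) trans-lactone F1. Horner–Wadsworth–Emmons methylenation of F1 (aq. HCHO, K2CO3, THF) then gives 15.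

Step 12. What may go wrong: addition to the wrong aldehyde face in the ring-closing transition state, or oligomerisation in competition with closure of the ten-membered ring. The fallback moves control of C5 from the C–C bond formation to a ketone reduction; it sets out from 22 and returns at 23. The ring closure is run as before and the C5-epimeric alcohol F2 (alone or mixed with 23) is oxidised with Dess–Martin periodinane to the cross-conjugated enone F3. Reagent-controlled reduction of F3 with (S)-2-methyl-CBS-oxazaborolidine and catecholborane (the C4 alkenyl carbon as the large group) should then give 23.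

Step 10. What may go wrong: electrophilic attack of the iodinating agent on the isobutenyl alkene in competition with iododesilylation. The fallback reverses the two unmasking operations so that the electron-rich alkene is gone before electrophilic iodine is used; it sets out from 19 and returns at 22. Dihydroxylation of 19 (OsO4 cat., NMO) would give the silyl diol F4 and periodate cleavage the silyl aldehyde F5; iododesilylation of F5 with NIS in MeCN/ClCH2CN then gives 22.

Further compounds
F1 | step 7 | methyl (2E,4R)-4-[(tert-butyldimethylsilyl)oxy]-4-[(2R,3S)-4-(diethoxyphosphoryl)-2-(2-methylprop-1-en-1-yl)-5-oxooxolan-3-yl]-2-[4-(trimethylsilyl)pent-4-en-1-ylidene]butanoate (epimers at the phosphorus-bearing carbon) | CCOP(=O)(OCC)C1C(=O)O[C@H](C=C(C)C)[C@H]1[C@H](O[Si](C)(C)C(C)(C)C)C/C(C(=O)OC)=C\CCC(=C)[Si](C)(C)C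
F2 | step 12 | methyl (3aR,4R,6E,11R,11aS)-11-hydroxy-3,10-dimethylidene-4-{[(2Z)-2-methylbut-2-enoyl]oxy}-2-oxo-2,3,3a,4,5,8,9,10,11,11a-decahydrocyclodeca[b]furan-6-carboxylate | C=C1C(=O)O[C@H]2[C@H]1[C@H](OC(=O)/C(C)=C\C)C/C(C(=O)OC)=C\CCC(=C)[C@H]2O
F3 | step 12 | methyl (3aR,4R,6E,11aS)-3,10-dimethylidene-4-{[(2Z)-2-methylbut-2-enoyl]oxy}-2,11-dioxo-2,3,3a,4,5,8,9,10,11,11a-decahydrocyclodeca[b]furan-6-carboxylate | C=C1C(=O)O[C@H]2[C@H]1[C@H](OC(=O)/C(C)=C\C)C/C(C(=O)OC)=C\CCC(=C)C2=O
F4 | step 10 | methyl (2E,4R)-4-[(2S,3R)-2-(1,2-dihydroxy-2-methylpropyl)-4-methylidene-5-oxooxolan-3-yl]-4-{[(2Z)-2-methylbut-2-enoyl]oxy}-2-[4-(trimethylsilyl)pent-4-en-1-ylidene]butanoate (carbinol epimers) | C=C1C(=O)O[C@H](C(O)C(C)(C)O)[C@H]1[C@H](OC(=O)/C(C)=C\C)C/C(C(=O)OC)=C\CCC(=C)[Si](C)(C)C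
F5 | step 10 | methyl (2E,4R)-4-[(2S,3R)-2-formyl-4-methylidene-5-oxooxolan-3-yl]-4-{[(2Z)-2-methylbut-2-enoyl]oxy}-2-[4-(trimethylsilyl)pent-4-en-1-ylidene]butanoate | C=C1C(=O)O[C@H](C=O)[C@H]1[C@H](OC(=O)/C(C)=C\C)C/C(C(=O)OC)=C\CCC(=C)[Si](C)(C)C
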